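**Plan**
- Retrosynthetic cuts, in order: C13–O/C14=C15 (epoxy iodide → tertiary allylic alcohol), C12–C13 (B-alkyl Suzuki coupling), C2(=O)–O8 (oxidative lactonization), C4–C5 (Ireland–Claisen from a C7 ester), and finally C8–C9 together with C5–C10 ([4+2]).
- Enabling feature: ring B (C5–C10) carries on C10 a methyl and the one-carbon arm C1, trans to the C11 arm on C9, while C7 can hold a removable oxygen; this is the pattern delivered by an (E)-2-methyl-4-oxobut-2-enoate and a 3-silyloxypenta-1,3-diene.
- Forward order: ring B first (steps 1–2); C8–O, C7–O and the C4 acid arm on the monocycle (steps 3–13); the lactone ring second (step 14); the C12–C16 chain last (steps 15–23).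
- Stereochemistry: C9/C10 from the chiral boron catalyst and the E-dienophile; C8 by enolate oxidation anti to the C9 arm; C7 by chelation-controlled reduction; C5 by suprafacial [3,3] transfer from C7; C13 from L-(+)-diethyl tartrate.

Key step: step 2

Remark 1: locants are those of the labdane skeleton (ring B = C5–C10; C17 on C8; C20 on C10; C1–C2 the lactone arm on C10; C3/C4/C18/C19 the acid arm on C5; C11–C16 the chain on C9); β is the face of ring B that carries C20, α the opposite face.
Remark 2: the cycloadduct is drawn as the formyl-endo isomer (C8 methyl α); its C8 epimer would be carried along, since both give the same dienolate in step 7.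
Remark 3: the facial sense of the boron catalyst is taken from the accepted binding model for α-substituted enals; both catalyst enantiomers are available.

**Step 1**
Reactants: 1 pent-1-en-3-one
Product: 2 (Z)-tert-butyl(dimethyl)(penta-1,3-dien-3-yloxy)silane
Conditions: TBSOTf, Et3N, Et2O, 0 °C
Reagents that add atoms: tert-butyldimethylsilyl trifluoromethanesulfonate, CC(C)(C)[Si](C)(C)OS(=O)(=O)C(F)(F)F
Why: Silyl enol ether formation by soft enolization (O-silylation, then amine deprotonation of the ethyl CH2) should give the 2-silyloxy diene as the Z enol ether, the geometry with the methyl anti to the vinyl group that a Diels–Alder diene needs.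

**Step 2**
Reactants: 2 (Z)-tert-butyl(dimethyl)(penta-1,3-dien-3-yloxy)silane; 3 ethyl (E)-3-methyl-4-oxobut-2-enoate
Product: 4 ethyl (1R,2R,6R)-3-[tert-butyl(dimethyl)silyl]oxy-6-formyl-2,6-dimethylcyclohex-3-ene-1-carboxylate
Conditions: (S)-3,3-diphenyl-1-(2-methylphenyl)tetrahydro-1H,3H-pyrrolo[1,2-c][1,3,2]oxazaborole (20 mol %), Tf2NH (18 mol %), CH2Cl2, −78 °C
Reagents that add atoms: none
Why: The boron cation formed from the oxazaborolidine and Tf2NH binds the formyl oxygen of 3 (formyl C–H···O contact, s-trans enal stacked on a phenyl group) and lowers its LUMO, and a concerted but asynchronous [4+2] follows in which C8, the enol-ether terminus of 2, bonds to C9 (β to the aldehyde) ahead of C5–C10. The closest known reaction type is the oxazaborolidinium-catalyzed Diels–Alder reaction of 2-silyloxy dienes with α-substituted α,β-unsaturated aldehydes. Ring B (C5–C10) closes by intermolecular suprafacial–suprafacial cycloaddition, both new σ bonds being made in the one step. C9 and C10 are fixed relative to each other by the E geometry of 3 (formyl C1 and ester C11 trans) and in the absolute sense by the (S)-catalyst, whose phenyl group covers one face of the bound enal so that C5 adds to the Re face of the formyl-bearing carbon. C8 follows from the outward methyl of the Z enol ether and the endo preference of the complexed formyl group, and its configuration is later erased. The step needs regioselectivity (C10 para to C7), secured by the silyloxy donor outweighing the terminal methyl and by activation of the aldehyde rather than the ester, and face selectivity, secured by the catalyst.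

**Step 3**
Reactants: 4 ethyl (1R,2R,6R)-3-[tert-butyl(dimethyl)silyl]oxy-6-formyl-2,6-dimethylcyclohex-3-ene-1-carboxylate
Product: 5 ethyl 3-[tert-butyl(dimethyl)silyl]oxy-6-ethenyl-2,6-dimethylcyclohex-3-ene-1-carboxylate (vinyl = C1=C2; stereocenters as in 4)
Conditions: Ph3PCH3Br, KOtBu, THF, 0 °C → rt
Reagents that add atoms: methyltriphenylphosphonium bromide, C[P+](c1ccccc1)(c1ccccc1)c1ccccc1.[Br-]
Why: Wittig methylenation, in which the non-enolizable neopentyl aldehyde reacts with the unstabilized ylide far faster than the hindered ester or the silyl enol ether, turns C1 into a vinyl group that already carries the future C2.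

**Step 4**
Reactants: 5 ethyl 3-[tert-butyl(dimethyl)silyl]oxy-6-ethenyl-2,6-dimethylcyclohex-3-ene-1-carboxylate
Product: 6 {3-[tert-butyl(dimethyl)silyl]oxy-6-ethenyl-2,6-dimethylcyclohex-3-en-1-yl}methanol (C11 carbinol; stereocenters as in 4)
Conditions: LiAlH4, THF, 0 °C
Reagents that add atoms: none
Why: Hydride reduction of the ester gives the C11 carbinol, the tert-butyldimethylsilyl enol ether and the isolated alkene being inert to aluminum hydride at this temperature.

**Step 5**
Reactants: 6 {3-[tert-butyl(dimethyl)silyl]oxy-6-ethenyl-2,6-dimethylcyclohex-3-en-1-yl}methanol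
Product: 7 C11 tert-butyldimethylsilyl ether of 6 (silyl ether plus silyl enol ether)
Conditions: TBSCl, imidazole, DMF, rt
Reagents that add atoms: tert-butyl(chloro)dimethylsilane, CC(C)(C)[Si](C)(C)Cl
Why: Standard silylation of a primary alcohol masks C11–OH for the enolate, acylation and oxidation steps that follow.

**Step 6**
Reactants: 7 C11 tert-butyldimethylsilyl ether of 6
Product: 8 5-({[tert-butyl(dimethyl)silyl]oxy}methyl)-4-ethenyl-4,6-dimethylcyclohex-2-en-1-one (C7 ketone; C5=C6)
Conditions: Pd(OAc)2 (1.1 equiv), MeCN, rt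
Reagents that add atoms: none
Why: Saegusa–Ito oxidation passes through a palladium enolate bound at C6 whose only β-hydrogens sit on C5, so the C5=C6 enone should form regiospecifically.

**Step 7**
Reactants: 8 5-({[tert-butyl(dimethyl)silyl]oxy}methyl)-4-ethenyl-4,6-dimethylcyclohex-2-en-1-one
Product: 10 6-hydroxy derivative of 8 (C8 α-OH and β-CH3), via potassium dienolate 9 (not isolated)
Conditions: KN(SiMe3)2, THF, −78 °C; then 2-(benzenesulfonyl)-3-phenyloxaziridine, −78 °C; AcOH quench
Reagents that add atoms: 2-(benzenesulfonyl)-3-phenyloxaziridine, O=S(=O)(c1ccccc1)N1OC1c1ccccc1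
Why: Enolate hydroxylation with an N-sulfonyloxaziridine (Davis oxidation): deprotonation is possible only at C8 because C10 is quaternary, and oxygen should be delivered to the α face of the cross-conjugated dienolate, anti to the adjacent β-CH2OTBS arm on C9, which sets C8 whichever C8 epimer of 8 is used.

**Step 8**
Reactants: 10 6-hydroxy derivative of 8 (C8 α-OH and β-CH3)
Product: 11 trans-diol 6-({[tert-butyl(dimethyl)silyl]oxy}methyl)-5-ethenyl-1,5-dimethylcyclohex-3-ene-1,2-diol (C7 β-OH; C8 α-OH)
Conditions: Zn(BH4)2, Et2O, −20 °C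
Reagents that add atoms: none
Why: Chelation-controlled 1,2-reduction of an α-hydroxy enone: zinc bridges the C7 carbonyl and the C8 hydroxyl, which holds the hydroxyl in the carbonyl plane and the C8 methyl axial on the β face, so hydride should enter from the α face and set C7 as the β-carbinol.

**Step 9**
Reactants: 11 trans-diol (C7 β-OH; C8 α-OH); 12 2-methylpropanoyl chloride
Product: 13 C7 β-(2-methylpropanoate) of 11 (tertiary C8 hydroxyl free)
Conditions: pyridine, DMAP (cat.), CH2Cl2, 0 °C
Reagents that add atoms: none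
Why: DMAP-catalyzed acylation distinguishes the secondary allylic hydroxyl from the tertiary one and gives the allylic isobutyrate needed for the sigmatropic step.

**Step 10**
Reactants: 13 C7 β-(2-methylpropanoate) of 11
Product: 16 2-methyl-2-[ring B]propanoic acid (C5 β-C(CH3)2CO2H; C6=C7; C8 α-OH), via silyl ketene acetal 14 (not isolated), via rearranged trimethylsilyl ester 15 (not isolated)
Conditions: LiN(iPr)2 (2.5 equiv), Me3SiCl–Et3N, THF, −78 °C → 65 °C; then 10% aq. citric acid
Reagents that add atoms: none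
Why: Ireland–Claisen rearrangement: the ketene acetal (no E/Z issue, its carbon bears two methyls; the C8 hydroxyl is silylated in the same operation) should undergo a suprafacial [3,3] shift that trades the β C7–O bond for a β C4–C5 bond, setting C5 and moving the alkene to C6=C7, after which mild acid frees the acid and the tertiary alcohol.

**Step 11**
Reactants: 16 2-methyl-2-[ring B]propanoic acid
Product: 17 2-(trimethylsilyl)ethyl ester of 16
Conditions: 2-(trimethylsilyl)ethanol, PPh3, DIAD, THF, 0 °C → rt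
Reagents that add atoms: 2-(trimethylsilyl)ethanol, C[Si](C)(C)CCO
Why: Mitsunobu esterification alkylates the hindered carboxylate on oxygen with the activated primary alcohol (the tertiary C8 alcohol cannot be activated) and installs an ester that only fluoride will later remove.

**Step 12**
Reactants: 17 2-(trimethylsilyl)ethyl ester of 16
Product: 19 primary alcohol (C10 α-CH2CH2OH; C6=C7 unchanged), via C2 borane 18 (not isolated)
Conditions: 9-BBN, THF, 50 °C; then NaOH, H2O2, 0 °C → rt
Reagents that add atoms: hydrogen peroxide, OO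
Why: Hydroboration–oxidation with the bulky 9-BBN should select the monosubstituted vinyl group over the flanked ring alkene and place boron, then oxygen, on terminal C2.

**Step 13**
Reactants: 19 primary alcohol (C10 α-CH2CH2OH; C6=C7)
Product: 20 ring-saturated diol (C2 primary OH; C8 α tertiary OH)
Conditions: H2 (3 atm), PtO2, EtOAc, rt
Reagents that add atoms: none
Why: Heterogeneous hydrogenation of the cis-disubstituted ring alkene creates no stereocenter, and platinum is preferred to palladium on carbon to avoid double-bond migration toward C5 and allylic C–O hydrogenolysis.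

**Step 14**
Reactants: 20 ring-saturated diol
Product: 23 bicyclic δ-lactone (2-oxabicyclo[3.3.1]nonan-3-one; C11 silyl ether; C3 silylethyl ester), via hydroxy aldehyde 21 (not isolated), via bridged lactol 22 (not isolated)
Conditions: TEMPO (20 mol %), PhI(OAc)2 (3 equiv), CH2Cl2, rt
Reagents that add atoms: none
Why: TEMPO/PhI(OAc)2 oxidative lactonization of a 1,5-diol: the primary alcohol is oxidized to the aldehyde, the cis (α) C8 hydroxyl traps it as the bridged lactol, and a second oxidation gives the lactone, closing the second ring by C2–O8 bond formation without touching a stereocenter.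

**Step 15**
Reactants: 23 bicyclic δ-lactone (C11 silyl ether)
Product: 24 lactone alcohol (C11–OH)
Conditions: HF·pyridine, pyridine, THF, 0 °C → rt
Reagents that add atoms: none
Why: Buffered HF cleaves the primary silyl ether (desilylation), while the 2-(trimethylsilyl)ethyl ester, which needs unbuffered fluoride ion, and the lactone should persist.

**Step 16**
Reactants: 24 lactone alcohol
Product: 25 lactone aldehyde (C11 formyl on C9)
Conditions: Dess–Martin periodinane, CH2Cl2, 0 °C → rt
Reagents that add atoms: none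
Why: Dess–Martin oxidation is non-basic, so the aldehyde should form without C9 epimerization or loss of the β-acyloxy group.

**Step 17**
Reactants: 25 lactone aldehyde
Product: 26 C9-vinyl lactone (C11=C12)
Conditions: Zn, CH2Br2, TiCl4, THF (reagent pre-formed); then 25, CH2Cl2, 0 °C → rt
Reagents that add atoms: dibromomethane, BrCBr
Why: Takai–Lombardo methylenation uses a non-basic gem-dimetallic reagent, which should convert the aldehyde to the vinyl group without E1cB opening of the lactone and without attacking the ester or lactone carbonyls.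

**Step 18**
Reactants: 27 but-2-yn-1-ol
Product: 29 (Z)-3-iodobut-2-en-1-ol, via cyclic vinylalanate 28 (not isolated)
Conditions: NaAlH2(OCH2CH2OCH3)2, THF, 0 °C → rt; then I2, −78 °C → 0 °C
Reagents that add atoms: iodine, II
Why: Hydroxyl-directed trans-hydroalumination places aluminum on C3 cis to the carbinol carbon in a five-membered alanate, and iodinolysis with retention gives the Z vinyl iodide.

**Step 19**
Reactants: 26 C9-vinyl lactone; 29 (Z)-3-iodobut-2-en-1-ol
Product: 31 (Z)-allylic alcohol (C9–CH2CH2–C(CH3)=CH–CH2OH), via C12 borane 30 (not isolated)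
Conditions: 9-BBN, THF, rt → 40 °C; then 29, Pd(dppf)Cl2 (5 mol %), AsPh3, aq. K3PO4, DMF, rt
Reagents that add atoms: none
Why: B-alkyl Suzuki–Miyaura coupling: anti-Markovnikov hydroboration of the C9 vinyl group gives the C12 borane, which couples with the vinyl iodide with retention of alkene geometry to form the C12–C13 bond.

**Step 20**
Reactants: 31 (Z)-allylic alcohol
Product: 32 (13R,14S)-13,14-epoxy-15-ol
Conditions: Ti(OiPr)4 (10 mol %), L-(+)-diethyl tartrate (12 mol %), t-BuOOH, 4 Å molecular sieves, CH2Cl2, −20 °C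
Reagents that add atoms: tert-butyl hydroperoxide, CC(C)(C)OO
Why: Sharpless asymmetric epoxidation: with L-(+)-diethyl tartrate a Z (nerol-type) allylic alcohol is epoxidized on the face that makes C13 R, under reagent control and independent of the remote ring stereocenters.

**Step 21**
Reactants: 32 (13R,14S)-13,14-epoxy-15-ol
Product: 33 13,14-epoxy-15-iodide (configuration as in 32)
Conditions: PPh3, I2, imidazole, THF, 0 °C
Reagents that add atoms: iodine, II
Why: Appel-type iodination (Garegg–Samuelsson conditions) replaces the primary hydroxyl by iodide without opening the epoxide.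

**Step 22**
Reactants: 33 13,14-epoxy-15-iodide
Product: 34 2-(trimethylsilyl)ethyl ester of the target (13R tertiary allylic alcohol)
Conditions: Zn dust, AcOH, EtOH, rt
Reagents that add atoms: none
Why: Reductive opening of a 2,3-epoxy iodide: zinc inserts into the C–I bond and β-elimination opens the epoxide, which should give the C14=C15 vinyl group and the C13 hydroxyl with C13 unchanged.

**Step 23**
Reactants: 34 2-(trimethylsilyl)ethyl ester of the target
Product: 35 target acid CNP0198729.3
Conditions: Bu4NF, THF, 0 °C → rt; then AcOH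
Reagents that add atoms: none
Why: Fluoride attacks silicon and fragments the 2-(trimethylsilyl)ethyl ester (β-elimination to ethene and the carboxylate) under conditions that should spare the lactone and the tertiary allylic alcohol.

**Compound list**
1 | pent-1-en-3-one | C=CC(=O)CC | starting material
2 | (Z)-tert-butyl(dimethyl)(penta-1,3-dien-3-yloxy)silane | C=C/C(O[Si](C)(C)C(C)(C)C)=C/C | intermediate
3 | ethyl (E)-3-methyl-4-oxobut-2-enoate | O=C/C(C)=C/C(=O)OCC | starting material
4 | ethyl (1R,2R,6R)-3-[tert-butyl(dimethyl)silyl]oxy-6-formyl-2,6-dimethylcyclohex-3-ene-1-carboxylate (C10 β-CH3/α-CHO, C9 β-CO2Et, C8 α-CH3, C6=C7 silyl enol ether) | O=C[C@@]1(C)[C@H](C(=O)OCC)[C@@H](C)C(O[Si](C)(C)C(C)(C)C)=CC1 | intermediate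
5 | ethyl 3-[tert-butyl(dimethyl)silyl]oxy-6-ethenyl-2,6-dimethylcyclohex-3-ene-1-carboxylate, stereocenters as in 4 | C=C[C@@]1(C)[C@H](C(=O)OCC)[C@@H](C)C(O[Si](C)(C)C(C)(C)C)=CC1 | intermediate
6 | {3-[tert-butyl(dimethyl)silyl]oxy-6-ethenyl-2,6-dimethylcyclohex-3-en-1-yl}methanol, stereocenters as in 4 | C=C[C@@]1(C)[C@H](CO)[C@@H](C)C(O[Si](C)(C)C(C)(C)C)=CC1 | intermediate
7 | C11 tert-butyldimethylsilyl ether of 6 | C=C[C@@]1(C)[C@H](CO[Si](C)(C)C(C)(C)C)[C@@H](C)C(O[Si](C)(C)C(C)(C)C)=CC1 | intermediate
8 | 5-({[tert-butyl(dimethyl)silyl]oxy}methyl)-4-ethenyl-4,6-dimethylcyclohex-2-en-1-one (C7 ketone, C5=C6; C10 β-CH3/α-vinyl, C9 β-CH2OTBS, C8 α-CH3) | C=C[C@@]1(C)[C@H](CO[Si](C)(C)C(C)(C)C)[C@@H](C)C(=O)C=C1 | intermediate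
9 | potassium cross-conjugated dienolate of 8 (C7–OK, C7=C8, C5=C6) | C=C[C@@]1(C)[C@H](CO[Si](C)(C)C(C)(C)C)C(C)=C([O-])C=C1.[K+] | intermediate (not isolated)
10 | 6-hydroxy derivative of 8: C8 α-OH, β-CH3 | C=C[C@@]1(C)[C@H](CO[Si](C)(C)C(C)(C)C)[C@@](C)(O)C(=O)C=C1 | intermediate
11 | 6-({[tert-butyl(dimethyl)silyl]oxy}methyl)-5-ethenyl-1,5-dimethylcyclohex-3-ene-1,2-diol: C7 β-OH, C8 α-OH (trans) | C=C[C@@]1(C)[C@H](CO[Si](C)(C)C(C)(C)C)[C@@](C)(O)[C@H](O)C=C1 | intermediate
12 | 2-methylpropanoyl chloride | CC(C)C(=O)Cl | starting material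
13 | C7 β-(2-methylpropanoate) of 11 | C=C[C@@]1(C)[C@H](CO[Si](C)(C)C(C)(C)C)[C@@](C)(O)[C@H](OC(=O)C(C)C)C=C1 | intermediate
14 | trimethylsilyl ketene acetal of 13, C8 hydroxyl as trimethylsilyl ether | C=C[C@@]1(C)[C@H](CO[Si](C)(C)C(C)(C)C)[C@@](C)(O[Si](C)(C)C)[C@H](OC(O[Si](C)(C)C)=C(C)C)C=C1 | intermediate (not isolated)
15 | rearranged trimethylsilyl ester: C5 β-C(CH3)2CO2SiMe3, C6=C7, C8 α-OSiMe3 | C=C[C@@]1(C)[C@H](CO[Si](C)(C)C(C)(C)C)[C@@](C)(O[Si](C)(C)C)C=C[C@@H]1C(C)(C)C(=O)O[Si](C)(C)C | intermediate (not isolated)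
16 | 2-methyl-2-[ring B]propanoic acid: C5 β-C(CH3)2CO2H, C6=C7, C8 α-OH/β-CH3, C9 β-CH2OTBS, C10 β-CH3/α-vinyl | C=C[C@@]1(C)[C@H](CO[Si](C)(C)C(C)(C)C)[C@@](C)(O)C=C[C@@H]1C(C)(C)C(=O)O | intermediate
17 | 2-(trimethylsilyl)ethyl ester of 16 | C=C[C@@]1(C)[C@H](CO[Si](C)(C)C(C)(C)C)[C@@](C)(O)C=C[C@@H]1C(C)(C)C(=O)OCC[Si](C)(C)C | intermediate
18 | B-alkyl-9-borabicyclo[3.3.1]nonane with boron on C2 (C8 hydroxyl shown free) | C1CC2CCCC(C1)B2CC[C@@]1(C)[C@H](CO[Si](C)(C)C(C)(C)C)[C@@](C)(O)C=C[C@@H]1C(C)(C)C(=O)OCC[Si](C)(C)C | intermediate (not isolated)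
19 | primary alcohol: C10 α-CH2CH2OH, C6=C7, C8 α-OH | OCC[C@@]1(C)[C@H](CO[Si](C)(C)C(C)(C)C)[C@@](C)(O)C=C[C@@H]1C(C)(C)C(=O)OCC[Si](C)(C)C | intermediate
20 | ring-saturated diol (C2 primary OH, C8 α tertiary OH) | OCC[C@@]1(C)[C@H](CO[Si](C)(C)C(C)(C)C)[C@@](C)(O)CC[C@@H]1C(C)(C)C(=O)OCC[Si](C)(C)C | intermediate
21 | C2 aldehyde of 20 | O=CC[C@@]1(C)[C@H](CO[Si](C)(C)C(C)(C)C)[C@@](C)(O)CC[C@@H]1C(C)(C)C(=O)OCC[Si](C)(C)C | intermediate (not isolated)
22 | bridged lactol (2-oxabicyclo[3.3.1]nonan-3-ol, anomeric mixture) | CC(C)(C)[Si](C)(C)OC[C@H]1[C@]2(C)CC(O)O[C@@]1(C)CC[C@@H]2C(C)(C)C(=O)OCC[Si](C)(C)C | intermediate (not isolated)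
23 | 2-(trimethylsilyl)ethyl 2-[9-({[tert-butyl(dimethyl)silyl]oxy}methyl)-1,5-dimethyl-3-oxo-2-oxabicyclo[3.3.1]nonan-6-yl]-2-methylpropanoate, ring configuration as in 35 | CC(C)(C)[Si](C)(C)OC[C@H]1[C@]2(C)CC(=O)O[C@@]1(C)CC[C@@H]2C(C)(C)C(=O)OCC[Si](C)(C)C | intermediate
24 | lactone alcohol (9-hydroxymethyl), ring configuration as in 35 | OC[C@H]1[C@]2(C)CC(=O)O[C@@]1(C)CC[C@@H]2C(C)(C)C(=O)OCC[Si](C)(C)C | intermediate
25 | lactone aldehyde (9-formyl), ring configuration as in 35 | O=C[C@H]1[C@]2(C)CC(=O)O[C@@]1(C)CC[C@@H]2C(C)(C)C(=O)OCC[Si](C)(C)C | intermediate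
26 | 9-ethenyl lactone (C11=C12), ring configuration as in 35 | C=C[C@H]1[C@]2(C)CC(=O)O[C@@]1(C)CC[C@@H]2C(C)(C)C(=O)OCC[Si](C)(C)C | intermediate
27 | but-2-yn-1-ol | CC#CCO | starting material
28 | sodium cyclic vinylalanate (aluminum on C3, oxygen-bound, two 2-methoxyethoxy ligands) | CC1=CCO[Al-]1(OCCOC)OCCOC.[Na+] | intermediate (not isolated)
29 | (Z)-3-iodobut-2-en-1-ol | C/C(I)=C/CO | intermediate
30 | B-alkyl-9-borabicyclo[3.3.1]nonane with boron on C12 | C1CC2CCCC(C1)B2CC[C@H]1[C@]2(C)CC(=O)O[C@@]1(C)CC[C@@H]2C(C)(C)C(=O)OCC[Si](C)(C)C | intermediate (not isolated)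
31 | 9-[(3Z)-5-hydroxy-3-methylpent-3-en-1-yl] lactone, ring configuration as in 35 | OC/C=C(/C)CC[C@H]1[C@]2(C)CC(=O)O[C@@]1(C)CC[C@@H]2C(C)(C)C(=O)OCC[Si](C)(C)C | intermediate
32 | (13R,14S)-13,14-epoxy-15-ol (cis-epoxide from the Z alkene) | OC[C@@H]3O[C@]3(C)CC[C@H]1[C@]2(C)CC(=O)O[C@@]1(C)CC[C@@H]2C(C)(C)C(=O)OCC[Si](C)(C)C | intermediate
33 | 13,14-epoxy-15-iodide, same spatial arrangement as 32 | IC[C@@H]3O[C@]3(C)CC[C@H]1[C@]2(C)CC(=O)O[C@@]1(C)CC[C@@H]2C(C)(C)C(=O)OCC[Si](C)(C)C | intermediate
34 | 2-(trimethylsilyl)ethyl ester of the target (13R) | C=C[C@](C)(O)CC[C@H]1[C@]2(C)CC(=O)O[C@@]1(C)CC[C@@H]2C(C)(C)C(=O)OCC[Si](C)(C)C | intermediate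
35 | 2-[(1S,5R,6S,9S)-9-[(3R)-3-hydroxy-3-methylpent-4-en-1-yl]-1,5-dimethyl-3-oxo-2-oxabicyclo[3.3.1]nonan-6-yl]-2-methylpropanoic acid (CNP0198729.3) | C=C[C@](C)(O)CC[C@H]1[C@]2(C)CC(=O)O[C@@]1(C)CC[C@@H]2C(C)(C)C(=O)O | target

**Step count**
Total: 23 steps. Longest linear sequence: 22 steps (steps 1–17 and 19–23); step 18 prepares the vinyl iodide separately.

**Steps most likely to fail**

1. Step 10. The [3,3] shift has to join a fully substituted ketene acetal carbon to a ring carbon that sits next to quaternary C10. It may be outrun by fragmentation of the silyl ketene acetal or by acyl transfer to the neighboring C8 oxygen. The fallback builds the quaternary C4 in two stages; it sets out from 11 and returns at 17. Acylation of 11 with propanoyl chloride (pyridine, DMAP) gives the C7 propanoate F1. LiN(iPr)2/Me3SiCl converts it into the less hindered silyl ketene acetal F2, which rearranges to the silyl ester F3 and, after aqueous citric acid, to the 2-substituted propanoic acid F4 (C4 epimers, both usable). Mitsunobu esterification with 2-(trimethylsilyl)ethanol gives the ester F5. LiN(iPr)2 (2.2 equiv, THF–DMPU, −78 °C) forms the dilithium alkoxide enolate F6, and iodomethane methylates it at C4 to give 17.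

2. Step 14. Lactol closure requires ring B to leave its chair so that C1 and the C8 oxygen become syn-axial. If this is slow, the oxidation stalls at the hydroxy aldehyde or the aldehyde is lost to side reactions. The fallback replaces the lactol pathway by acyl activation; it sets out from 20 and returns at 23. TEMPO/PhI(OAc)2 in MeCN–water oxidizes 20 to the hydroxy acid F7. 2,4,6-Trichlorobenzoyl chloride/Et3N converts it into the mixed anhydride F8, which DMAP in toluene at 80 °C should close onto the tertiary C8 hydroxyl (Yamaguchi lactonization) to give 23.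

3. Step 7. Face selectivity in the oxygen transfer to the dienolate may be poor, and because C8 relays to C7 and C7 to C5, a β-hydroxylated fraction would enter the wrong series. The fallback replaces enolate oxidation by a Rubottom oxidation of an isolated neutral dienol ether; it sets out from 8 and returns at 10. Me3SiOTf/Et3N gives the trimethylsilyl dienol ether F9, in which A(1,2) strain with the C8 methyl holds the C9 arm pseudoaxial over the β face. Dimethyldioxirane (acetone, −78 °C) should epoxidize the enol-ether double bond from the α face to the silyloxy oxirane F10, which opens with 1,4-silyl shift to the α-silyloxy enone F11. Citric acid in methanol then frees 10.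

**Further compounds**
F1 | step 10 | C7 β-propanoate of 11 | C=C[C@@]1(C)[C@H](CO[Si](C)(C)C(C)(C)C)[C@@](C)(O)[C@H](OC(=O)CC)C=C1
F2 | step 10 | trimethylsilyl ketene acetal of F1 with C8 trimethylsilyl ether | C=C[C@@]1(C)[C@H](CO[Si](C)(C)C(C)(C)C)[C@@](C)(O[Si](C)(C)C)[C@H](OC(O[Si](C)(C)C)=CC)C=C1
F3 | step 10 | rearranged trimethylsilyl 2-[ring B]propanoate with C8 trimethylsilyl ether | C=C[C@@]1(C)[C@H](CO[Si](C)(C)C(C)(C)C)[C@@](C)(O[Si](C)(C)C)C=C[C@@H]1C(C)C(=O)O[Si](C)(C)C
F4 | step 10 | 2-[ring B]propanoic acid (C5 β; C4 epimers) | C=C[C@@]1(C)[C@H](CO[Si](C)(C)C(C)(C)C)[C@@](C)(O)C=C[C@@H]1C(C)C(=O)O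
F5 | step 10 | 2-(trimethylsilyl)ethyl ester of F4 | C=C[C@@]1(C)[C@H](CO[Si](C)(C)C(C)(C)C)[C@@](C)(O)C=C[C@@H]1C(C)C(=O)OCC[Si](C)(C)C
F6 | step 10 | dilithium alkoxide enolate of F5 | C=C[C@@]1(C)[C@H](CO[Si](C)(C)C(C)(C)C)[C@@](C)([O-])C=C[C@@H]1C(C)=C([O-])OCC[Si](C)(C)C.[Li+].[Li+]
F7 | step 14 | hydroxy acid (C10 α-CH2CO2H, C8 α-OH) | OC(=O)C[C@@]1(C)[C@H](CO[Si](C)(C)C(C)(C)C)[C@@](C)(O)CC[C@@H]1C(C)(C)C(=O)OCC[Si](C)(C)C
F8 | step 14 | mixed anhydride of F7 with 2,4,6-trichlorobenzoic acid | O=C(C[C@@]1(C)[C@H](CO[Si](C)(C)C(C)(C)C)[C@@](C)(O)CC[C@@H]1C(C)(C)C(=O)OCC[Si](C)(C)C)OC(=O)c1c(Cl)cc(Cl)cc1Cl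
F9 | step 7 | trimethylsilyl dienol ether of 8 | C=C[C@@]1(C)[C@H](CO[Si](C)(C)C(C)(C)C)C(C)=C(O[Si](C)(C)C)C=C1
F10 | step 7 | α-face 7,8-epoxide of F9 (silyloxy oxirane) | C=C[C@@]1(C)[C@H](CO[Si](C)(C)C(C)(C)C)[C@@]2(C)O[C@@]2(O[Si](C)(C)C)C=C1
F11 | step 7 | C8 α-trimethylsilyloxy enone | C=C[C@@]1(C)[C@H](CO[Si](C)(C)C(C)(C)C)[C@@](C)(O[Si](C)(C)C)C(=O)C=C1
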